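Ring B of the chromene (C4a, C5, C6, C7, C8, C8a) is a disguised 3-alkoxysalicylate: C4a carries carbon (C4), C8a the ring oxygen O1, C8 a hydroxyl, while C5, C6 and C7 bear prenyl, the arylpropyl chain and hydrogen. The route therefore assembles this ring from two acyclic pieces in a TiCl4-mediated [3+3] cyclocondensation that forms C7–C8 and C4a–C5 and delivers all six substituents at once. The partners are a 4-allyloxy-1,3-bis(trimethylsilyloxy)diene (C4a, C8a, C8) and a 2-alkyl-3-silyloxy enone (C7, C6, C5) carrying the prenyl ketone and the protected ring A chain. Ester reduction, isobutenyl addition and oxa-6π closure then build the pyran ring.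

Key step: step 10

Remark on the chemistry: the silyl enol ethers, the enaminone and the quinone methide arise as geometric mixtures or equilibrate, and all isomers converge on the next compound, so their SMILES carry no double-bond descriptors. The target has no stereocentre.

Step 1
Reactants: 1 methyl 4-chloroacetoacetate; 2 allyl alcohol (prop-2-en-1-ol)
Product: 3 methyl 4-(allyloxy)-3-oxobutanoate
Conditions: NaH (2.2 equiv), THF, 0 °C → rt; dil. HCl work-up
Reagents that add atoms: none
Why: Williamson ether synthesis on the sodium enolate of the chloro keto ester, in which allyl oxide displaces the primary chloride while enolate formation shields the methyl ester from transesterification.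

Step 2
Reactants: 3 methyl 4-(allyloxy)-3-oxobutanoate
Product: 4 methyl 4-(allyloxy)-3-(trimethylsilyloxy)but-2-enoate
Conditions: Me3SiCl (1.5 equiv), Et3N (1.5 equiv), toluene, rt
Reagents that add atoms: chlorotrimethylsilane, C[Si](C)(C)Cl
Why: Soft enolisation and O-silylation of the β-keto ester should give the conjugated silyl enol ether, the first stage of a Chan-type diene synthesis.

Step 3
Reactants: 4 methyl 4-(allyloxy)-3-(trimethylsilyloxy)but-2-enoate
Product: 5 4-(allyloxy)-1-methoxy-1,3-bis(trimethylsilyloxy)buta-1,3-diene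
Conditions: LiN(i-Pr)2 (1.3 equiv), THF, −78 °C; Me3SiCl, −78 → 0 °C; used crude at once
Reagents that add atoms: chlorotrimethylsilane, C[Si](C)(C)Cl
Why: Kinetic γ-deprotonation of the vinylogous ester and O-silylation of the lithium dienolate complete the 1,3-bis(silyloxy)diene (Chan–Brownbridge diene synthesis), and trapping at −78 °C with cold handling keeps the allyl enol ether from sigmatropic rearrangement.

Step 4
Reactants: 6 4-bromo-3-methoxyphenol
Product: 7 (4-bromo-3-methoxyphenoxy)triisopropylsilane
Conditions: i-Pr3SiCl, imidazole, DMF, rt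
Reagents that add atoms: chlorotriisopropylsilane, CC(C)[Si](Cl)(C(C)C)C(C)C
Why: Imidazole-promoted silylation of the phenol gives a bulky aryl silyl ether that should tolerate aqueous phosphate, amines, TiCl4 at low temperature and hydride reagents.

Step 5
Reactants: 7 (4-bromo-3-methoxyphenoxy)triisopropylsilane; 8 pent-4-en-1-ol
Product: 10 5-[2-methoxy-4-(triisopropylsilyloxy)phenyl]pentan-1-ol, via B-(5-hydroxypentyl)-9-BBN 9 (not isolated)
Conditions: 8, 9-BBN-H (2.2 equiv), THF, 0 °C → rt; then 7, PdCl2(dppf) (3 mol %), K3PO4 (3 M aq), DMF, 60 °C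
Reagents that add atoms: none
Why: Anti-Markovnikov hydroboration of the terminal alkene followed by B-alkyl Suzuki–Miyaura coupling, in which zerovalent palladium inserts into the aryl C–Br bond and the primary alkyl group is transferred from boron, should join the chain to ring A; the extra borane covers the free hydroxyl, which is released on work-up.

Step 6
Reactants: 10 5-[2-methoxy-4-(triisopropylsilyloxy)phenyl]pentan-1-ol
Product: 11 5-[2-methoxy-4-(triisopropylsilyloxy)phenyl]pentanal
Conditions: TEMPO (10 mol %), PhI(OAc)2 (1.1 equiv), CH2Cl2, rt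
Reagents that add atoms: none
Why: Oxoammonium (TEMPO/PhI(OAc)2) oxidation of the primary alcohol stops at the aldehyde and should leave the silyl ether and the electron-rich arene untouched.

Step 7
Reactants: 11 5-[2-methoxy-4-(triisopropylsilyloxy)phenyl]pentanal
Product: 12 4-{(E)-5-[2-methoxy-4-(triisopropylsilyloxy)phenyl]pent-1-en-1-yl}morpholine
Conditions: morpholine (1.2 equiv), 4 Å MS, toluene, rt; filter, evaporate
Reagents that add atoms: morpholine, C1COCCN1
Why: Condensation of the unbranched aldehyde with the secondary amine under dehydrating conditions should give the (E)-enamine, the nucleophile for a Stork acylation.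

Step 8
Reactants: 12 4-{(E)-5-[2-methoxy-4-(triisopropylsilyloxy)phenyl]pent-1-en-1-yl}morpholine (2 equiv); 13 4-methylpent-3-enoic acid
Product: 16 (Z)-1-hydroxy-2-{3-[2-methoxy-4-(triisopropylsilyloxy)phenyl]propyl}-6-methylhepta-1,5-dien-3-one (chelated enol of the 2-formyl ketone), via 4-methylpent-3-enoyl chloride 14 (not isolated), via morpholino dienone 15 (not isolated)
Conditions: 13, (COCl)2, DMF (cat.), CH2Cl2, 0 °C, evaporate; add to 12 (2 equiv), CH2Cl2, −40 → 0 °C; then 1 M HCl, THF, rt
Reagents that add atoms: water, O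
Why: Stork enamine C-acylation with the freshly made acid chloride, using a second equivalent of enamine as HCl acceptor so that no tertiary amine can turn the β,γ-unsaturated acid chloride into a vinylketene, followed by mild acid hydrolysis of the vinylogous amide to the 2-formyl ketone, which rests as its chelated enol; the protonated equivalent of enamine returns aldehyde 11 for reuse.

Step 9
Reactants: 16 (Z)-1-hydroxy-2-{3-[2-methoxy-4-(triisopropylsilyloxy)phenyl]propyl}-6-methylhepta-1,5-dien-3-one
Product: 17 2-{3-[2-methoxy-4-(triisopropylsilyloxy)phenyl]propyl}-6-methyl-1-(trimethylsilyloxy)hepta-1,5-dien-3-one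
Conditions: Me3SiCl (1.3 equiv), Et3N (1.4 equiv), CH2Cl2, 0 °C → rt; filter under argon, use crude
Reagents that add atoms: chlorotrimethylsilane, C[Si](C)(C)Cl
Why: O-Silylation of the hydroxymethylene enol gives the 3-silyloxy enone, and because only the 1,3-dicarbonyl is deprotonated the prenyl methylene is not enolised and the olefin should stay out of conjugation.

Step 10
Reactants: 5 4-(allyloxy)-1-methoxy-1,3-bis(trimethylsilyloxy)buta-1,3-diene (1.5 equiv); 17 2-{3-[2-methoxy-4-(triisopropylsilyloxy)phenyl]propyl}-6-methyl-1-(trimethylsilyloxy)hepta-1,5-dien-3-one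
Product: 19 methyl 3-(allyloxy)-2-hydroxy-5-{3-[2-methoxy-4-(triisopropylsilyloxy)phenyl]propyl}-6-(3-methylbut-2-en-1-yl)benzoate, via open-chain enone keto ester 18 (not isolated)
Conditions: TiCl4 (1.1 equiv), 4 Å MS, CH2Cl2, −78 → 0 °C; ice-water quench
Reagents that add atoms: none
Why: TiCl4 binds the carbonyl of 17 and the terminal carbon of diene 5 adds in a Mukaiyama–Michael fashion to the silyloxy-bearing CH, the vinylogous formyl carbon, which makes C7–C8; loss of trimethylsilanol then restores the enone in the titanium-bound open-chain intermediate 18. The central carbon of its β-keto ester unit next attacks the prenyl ketone in an intramolecular aldol, a 6-(enolendo)-exo-trig closure of ring B that makes C4a–C5, and dehydration with enolisation aromatises the ring. The closest known reaction type is the TiCl4-mediated formal [3+3] cyclocondensation of 1,3-bis(silyloxy)-1,3-dienes with 3-silyloxy-2-en-1-ones, which covers 4-alkoxy dienes and enones derived from 2-formyl ketones. No stereocentre is created in the product, since the transient centre at C8 is erased on aromatisation. The step needs regioselectivity (diene terminus to the CH, central carbon to the ketone), which the higher electrophilicity and lower hindrance of the silyloxymethine compared with the doubly flanked ketone should secure, so that prenyl lands on C5 and hydrogen on C7. It also needs the skipped olefin and the allyl ether to survive, which the base-free medium, low temperature and cold quench are chosen to ensure.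

Step 11
Reactants: 19 methyl 3-(allyloxy)-2-hydroxy-5-{3-[2-methoxy-4-(triisopropylsilyloxy)phenyl]propyl}-6-(3-methylbut-2-en-1-yl)benzoate
Product: 20 2-(allyloxy)-6-(hydroxymethyl)-4-{3-[2-methoxy-4-(triisopropylsilyloxy)phenyl]propyl}-5-(3-methylbut-2-en-1-yl)phenol
Conditions: i-Bu2AlH (4 equiv), CH2Cl2, −78 → 0 °C; aq. potassium sodium tartrate
Reagents that add atoms: none
Why: Hydride reduction of the ester by i-Bu2AlH, proceeding through the aluminium phenoxide, should give the benzylic alcohol without touching the aryl silyl ether, the allyl ether or the olefins.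

Step 12
Reactants: 20 2-(allyloxy)-6-(hydroxymethyl)-4-{3-[2-methoxy-4-(triisopropylsilyloxy)phenyl]propyl}-5-(3-methylbut-2-en-1-yl)phenol
Product: 21 3-(allyloxy)-2-hydroxy-5-{3-[2-methoxy-4-(triisopropylsilyloxy)phenyl]propyl}-6-(3-methylbut-2-en-1-yl)benzaldehyde
Conditions: MnO2 (activated, 15 equiv), CH2Cl2, rt
Reagents that add atoms: none
Why: Heterogeneous MnO2 oxidation is selective for the benzylic alcohol, and the hydrogen-bonded salicylaldehyde should resist over-oxidation.

Step 13
Reactants: 21 3-(allyloxy)-2-hydroxy-5-{3-[2-methoxy-4-(triisopropylsilyloxy)phenyl]propyl}-6-(3-methylbut-2-en-1-yl)benzaldehyde; 22 2-methylprop-1-enylmagnesium bromide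
Product: 23 2-(allyloxy)-6-(1-hydroxy-3-methylbut-2-en-1-yl)-4-{3-[2-methoxy-4-(triisopropylsilyloxy)phenyl]propyl}-5-(3-methylbut-2-en-1-yl)phenol (racemic)
Conditions: 22 (3 equiv, THF solution), THF, −20 → 0 °C; H2O quench
Reagents that add atoms: none
Why: Grignard 1,2-addition to the aldehyde after deprotonation of the phenol should give the benzylic-allylic carbinol as a racemate, whose single stereocentre is erased in the next step.

Step 14
Reactants: 23 2-(allyloxy)-6-(1-hydroxy-3-methylbut-2-en-1-yl)-4-{3-[2-methoxy-4-(triisopropylsilyloxy)phenyl]propyl}-5-(3-methylbut-2-en-1-yl)phenol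
Product: 25 8-(allyloxy)-6-{3-[2-methoxy-4-(triisopropylsilyloxy)phenyl]propyl}-2,2-dimethyl-5-(3-methylbut-2-en-1-yl)-2H-chromene, via ortho-quinone methide 24 (not isolated)
Conditions: PPTS (5 mol %), 4 Å MS, toluene, 40 °C
Reagents that add atoms: none
Why: Mild acid-promoted loss of water from the doubly activated carbinol gives the ortho-quinone methide, a 1-oxatriene that closes at its dimethyl-substituted terminus by oxa-6π electrocyclisation (the known cyclodehydration of 2-(1-hydroxyalk-2-enyl)phenols to 2H-chromenes).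

Step 15
Reactants: 25 8-(allyloxy)-6-{3-[2-methoxy-4-(triisopropylsilyloxy)phenyl]propyl}-2,2-dimethyl-5-(3-methylbut-2-en-1-yl)-2H-chromene
Product: 27 Kazinol N (6-[3-(4-hydroxy-2-methoxyphenyl)propyl]-2,2-dimethyl-5-(3-methylbut-2-en-1-yl)-2H-chromen-8-ol), via 8-hydroxychromene silyl ether 26 (not isolated)
Conditions: Pd(PPh3)4 (5 mol %), morpholine (5 equiv), THF, rt; then Bu4NF/AcOH (1:1, 1.5 equiv), 0 °C → rt
Reagents that add atoms: none
Why: Tsuji–Trost deallylation (zerovalent palladium ionises the aryl allyl ether and morpholine captures the π-allyl fragment) followed in the same flask by acetic acid-buffered fluoride cleavage of the aryl silyl ether should release both phenols without strong acid or base.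

Compound list
1 | methyl 4-chloroacetoacetate | COC(=O)CC(=O)CCl | starting material
2 | allyl alcohol | C=CCO | starting material
3 | methyl 4-(allyloxy)-3-oxobutanoate | COC(=O)CC(=O)COCC=C | intermediate
4 | methyl 4-(allyloxy)-3-(trimethylsilyloxy)but-2-enoate (geometric mixture) | COC(=O)C=C(O[Si](C)(C)C)COCC=C | intermediate
5 | 4-(allyloxy)-1-methoxy-1,3-bis(trimethylsilyloxy)buta-1,3-diene (geometric mixture) | COC(O[Si](C)(C)C)=CC(O[Si](C)(C)C)=COCC=C | intermediate
6 | 4-bromo-3-methoxyphenol | COc1cc(O)ccc1Br | starting material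
7 | (4-bromo-3-methoxyphenoxy)triisopropylsilane | COc1cc(O[Si](C(C)C)(C(C)C)C(C)C)ccc1Br | intermediate
8 | pent-4-en-1-ol | C=CCCCO | starting material
9 | 5-(9-borabicyclo[3.3.1]nonan-9-yl)pentan-1-ol (hydroxyl partly carried as its borinate) | OCCCCCB1C2CCCC1CCC2 | intermediate (not isolated)
10 | 5-[2-methoxy-4-(triisopropylsilyloxy)phenyl]pentan-1-ol | COc1cc(O[Si](C(C)C)(C(C)C)C(C)C)ccc1CCCCCO | intermediate
11 | 5-[2-methoxy-4-(triisopropylsilyloxy)phenyl]pentanal | COc1cc(O[Si](C(C)C)(C(C)C)C(C)C)ccc1CCCCC=O | intermediate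
12 | 4-{(E)-5-[2-methoxy-4-(triisopropylsilyloxy)phenyl]pent-1-en-1-yl}morpholine | COc1cc(O[Si](C(C)C)(C(C)C)C(C)C)ccc1CCC/C=C/N1CCOCC1 | intermediate
13 | 4-methylpent-3-enoic acid | CC(C)=CCC(O)=O | starting material
14 | 4-methylpent-3-enoyl chloride | CC(C)=CCC(Cl)=O | intermediate (not isolated)
15 | 2-{3-[2-methoxy-4-(triisopropylsilyloxy)phenyl]propyl}-6-methyl-1-(morpholin-4-yl)hepta-1,5-dien-3-one | CC(C)=CCC(=O)C(CCCc1ccc(O[Si](C(C)C)(C(C)C)C(C)C)cc1OC)=CN1CCOCC1 | intermediate (not isolated)
16 | (Z)-1-hydroxy-2-{3-[2-methoxy-4-(triisopropylsilyloxy)phenyl]propyl}-6-methylhepta-1,5-dien-3-one (enol of the 2-formyl ketone) | CC(C)=CCC(=O)/C(CCCc1ccc(O[Si](C(C)C)(C(C)C)C(C)C)cc1OC)=C\O | intermediate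
17 | 2-{3-[2-methoxy-4-(triisopropylsilyloxy)phenyl]propyl}-6-methyl-1-(trimethylsilyloxy)hepta-1,5-dien-3-one (geometric mixture) | CC(C)=CCC(=O)C(CCCc1ccc(O[Si](C(C)C)(C(C)C)C(C)C)cc1OC)=CO[Si](C)(C)C | intermediate
18 | methyl 4-(allyloxy)-6-{3-[2-methoxy-4-(triisopropylsilyloxy)phenyl]propyl}-10-methyl-3,7-dioxoundeca-5,9-dienoate (racemic, titanium-bound in the flask) | COC(=O)CC(=O)C(OCC=C)C=C(CCCc1ccc(O[Si](C(C)C)(C(C)C)C(C)C)cc1OC)C(=O)CC=C(C)C | intermediate (not isolated)
19 | methyl 3-(allyloxy)-2-hydroxy-5-{3-[2-methoxy-4-(triisopropylsilyloxy)phenyl]propyl}-6-(3-methylbut-2-en-1-yl)benzoate | COC(=O)c1c(O)c(OCC=C)cc(CCCc2ccc(O[Si](C(C)C)(C(C)C)C(C)C)cc2OC)c1CC=C(C)C | intermediate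
20 | 2-(allyloxy)-6-(hydroxymethyl)-4-{3-[2-methoxy-4-(triisopropylsilyloxy)phenyl]propyl}-5-(3-methylbut-2-en-1-yl)phenol | OCc1c(O)c(OCC=C)cc(CCCc2ccc(O[Si](C(C)C)(C(C)C)C(C)C)cc2OC)c1CC=C(C)C | intermediate
21 | 3-(allyloxy)-2-hydroxy-5-{3-[2-methoxy-4-(triisopropylsilyloxy)phenyl]propyl}-6-(3-methylbut-2-en-1-yl)benzaldehyde | O=Cc1c(O)c(OCC=C)cc(CCCc2ccc(O[Si](C(C)C)(C(C)C)C(C)C)cc2OC)c1CC=C(C)C | intermediate
22 | 2-methylprop-1-enylmagnesium bromide | CC(C)=C[Mg]Br | starting material
23 | 2-(allyloxy)-6-(1-hydroxy-3-methylbut-2-en-1-yl)-4-{3-[2-methoxy-4-(triisopropylsilyloxy)phenyl]propyl}-5-(3-methylbut-2-en-1-yl)phenol (racemic) | CC(C)=CC(O)c1c(O)c(OCC=C)cc(CCCc2ccc(O[Si](C(C)C)(C(C)C)C(C)C)cc2OC)c1CC=C(C)C | intermediate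
24 | 2-(allyloxy)-4-{3-[2-methoxy-4-(triisopropylsilyloxy)phenyl]propyl}-6-(3-methylbut-2-en-1-ylidene)-5-(3-methylbut-2-en-1-yl)cyclohexa-2,4-dien-1-one (ortho-quinone methide) | O=C1C(OCC=C)=CC(CCCc2ccc(O[Si](C(C)C)(C(C)C)C(C)C)cc2OC)=C(CC=C(C)C)C1=CC=C(C)C | intermediate (not isolated)
25 | 8-(allyloxy)-6-{3-[2-methoxy-4-(triisopropylsilyloxy)phenyl]propyl}-2,2-dimethyl-5-(3-methylbut-2-en-1-yl)-2H-chromene | COc1cc(O[Si](C(C)C)(C(C)C)C(C)C)ccc1CCCc1cc(OCC=C)c2c(c1CC=C(C)C)C=CC(C)(C)O2 | intermediate
26 | 6-{3-[2-methoxy-4-(triisopropylsilyloxy)phenyl]propyl}-2,2-dimethyl-5-(3-methylbut-2-en-1-yl)-2H-chromen-8-ol | COc1cc(O[Si](C(C)C)(C(C)C)C(C)C)ccc1CCCc1cc(O)c2c(c1CC=C(C)C)C=CC(C)(C)O2 | intermediate (not isolated)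
27 | Kazinol N, 6-[3-(4-hydroxy-2-methoxyphenyl)propyl]-2,2-dimethyl-5-(3-methylbut-2-en-1-yl)-2H-chromen-8-ol | COc1cc(O)ccc1CCCc1cc(O)c2c(c1CC=C(C)C)C=CC(C)(C)O2 | target

Total step count: 15. Longest linear sequence: 12 steps (steps 4 to 15, from 4-bromo-3-methoxyphenol); the diene arm (steps 1 to 3) joins at step 10.

Steps most likely to fail

1. Step 10. The first C–C bond may form at the ketone carbon instead of the silyloxymethine, which would scramble the ring substitution. The skipped olefin may also slide into conjugation or pick up HCl on warming, and the Lewis acid may trigger a [3,3] shift of the allyl enol ether of the diene before it reacts. The fallback sets out from 16 and comes back at 19. Acetalisation of 16 (HC(OMe)3, MeOH, PPTS cat., rt) should give the β-keto acetal 1,1-dimethoxy-2-{3-[2-methoxy-4-(triisopropylsilyloxy)phenyl]propyl}-6-methylhept-5-en-3-one F1. Condensation of F1 with diene 5 (TiCl4, CH2Cl2, −78 °C) then begins as a Mukaiyama-type substitution at the ionised acetal carbon instead of a conjugate addition. The site of the first bond is thereby fixed by the acetal alone, and the same aldol closure and aromatisation, with loss of methanol, lead to 19.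

2. Step 8. The acid chloride may lose HCl to a vinylketene, the enamine may be acylated on nitrogen, or the olefin may migrate into conjugation during acylation or hydrolysis. The fallback sets out from 7 (with 14) and comes back at 16. Hydroboration of commercial methyl pent-4-enoate (C=CCCC(=O)OC) with 9-BBN-H gives methyl 5-(9-borabicyclo[3.3.1]nonan-9-yl)pentanoate F2, and B-alkyl Suzuki coupling with 7 (PdCl2(dppf), K3PO4) should give methyl 5-[2-methoxy-4-(triisopropylsilyloxy)phenyl]pentanoate F3. A titanium-mediated crossed Claisen condensation with 14 (TiCl4, Bu3N, N-methylimidazole cat., CH2Cl2, −45 °C) acylates the ester at its α-carbon to methyl 2-{3-[2-methoxy-4-(triisopropylsilyloxy)phenyl]propyl}-6-methyl-3-oxohept-5-enoate F4. LiAlH4 (THF, 0 °C) reduces both carbonyls to 2-{3-[2-methoxy-4-(triisopropylsilyloxy)phenyl]propyl}-6-methylhept-5-ene-1,3-diol F5, and NaHCO3-buffered Dess–Martin oxidation of both carbinols returns 16. The regiochemistry of the 1,3-dicarbonyl is again fixed by which carbon carried the ester.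

3. Step 14. Under acid the benzylic-allylic cation may be captured by the neighbouring prenyl olefin in a carbocyclisation, or the prenyl double bond may hydrate or migrate before the phenolic oxygen closes the ring. The fallback sets out from 21, bypasses 23 and comes back at 25. A Petasis-type condensation of 21 with 2-methylprop-1-enylboronic acid (CC(C)=CB(O)O) and dibenzylamine (dioxane, 90 °C) forms the iminium, and phenoxide-bound boron delivers the alkenyl group to give the aminophenol 2-(allyloxy)-6-[1-(dibenzylamino)-3-methylbut-2-en-1-yl]-4-{3-[2-methoxy-4-(triisopropylsilyloxy)phenyl]propyl}-5-(3-methylbut-2-en-1-yl)phenol F6. This loses dibenzylamine thermally under neutral conditions to the same oxatriene 24, which closes to 25.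

Further compounds
F1 | step 10 | 1,1-dimethoxy-2-{3-[2-methoxy-4-(triisopropylsilyloxy)phenyl]propyl}-6-methylhept-5-en-3-one (racemic) | COC(OC)C(CCCc1ccc(O[Si](C(C)C)(C(C)C)C(C)C)cc1OC)C(=O)CC=C(C)C
F2 | step 8 | methyl 5-(9-borabicyclo[3.3.1]nonan-9-yl)pentanoate | COC(=O)CCCCB1C2CCCC1CCC2
F3 | step 8 | methyl 5-[2-methoxy-4-(triisopropylsilyloxy)phenyl]pentanoate | COC(=O)CCCCc1ccc(O[Si](C(C)C)(C(C)C)C(C)C)cc1OC
F4 | step 8 | methyl 2-{3-[2-methoxy-4-(triisopropylsilyloxy)phenyl]propyl}-6-methyl-3-oxohept-5-enoate (racemic) | COC(=O)C(CCCc1ccc(O[Si](C(C)C)(C(C)C)C(C)C)cc1OC)C(=O)CC=C(C)C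
F5 | step 8 | 2-{3-[2-methoxy-4-(triisopropylsilyloxy)phenyl]propyl}-6-methylhept-5-ene-1,3-diol (diastereomer mixture) | OCC(CCCc1ccc(O[Si](C(C)C)(C(C)C)C(C)C)cc1OC)C(O)CC=C(C)C
F6 | step 14 | 2-(allyloxy)-6-[1-(dibenzylamino)-3-methylbut-2-en-1-yl]-4-{3-[2-methoxy-4-(triisopropylsilyloxy)phenyl]propyl}-5-(3-methylbut-2-en-1-yl)phenol (racemic) | CC(C)=CC(N(Cc1ccccc1)Cc1ccccc1)c1c(O)c(OCC=C)cc(CCCc2ccc(O[Si](C(C)C)(C(C)C)C(C)C)cc2OC)c1CC=C(C)C
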